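**Plan**
- Retrosynthetic cuts, in order: C4–C11 (hydroxymethylation of a C4 enol triflate); the C10–O coumarate; C10/C7 back to an α-hydroxy-β-keto ester; the C8–C9 bond, contracting the cyclopentane C5–C6–C7–C8–C9 to the cyclobutane C5–C6–C7–C9 with C8 as an exocyclic oxalyl carbon on C7; the cyclobutane bonds C5–C6 and C7–C9 ([2+2]); the C1–O ester.
- Forward: the pyran ring comes first, by dearomatising furfuryl alcohol; a cyclobutane is fused on at C5–C9; the four-membered ring is enlarged to the cyclopentane; C10 and C11 are finished last.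
- Enabling feature: C7(O)–C8(OH)(C10) is a tertiary α-ketol array. C8, with its OH and C10, can therefore start as the acyl carbon of a 1-oxalylcyclobutanol whose C7–C9 bond shifts to C8.
- Stereochemistry: C1 by catalyst-controlled dynamic kinetic acylation, which also installs the final C1 ester (its stereocentre is bought); C9 by addition anti to the C1 group; C5 by cis ring fusion; C8 relayed from C7 through the chelated shift; C7 by hydroxyl-directed hydride.

Key step: step 9

Remark: iridoid locants are used throughout (C1 acetal, O2, C3=C4, C5/C9 ring fusion, C6–C8, C10 on C8, C11 on C4); β is the face of H-5/H-9, α the opposite face.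
Assumption: (S)-3-methylpentanoic acid is bought, and the benzotetramisole enantiomer written in step 3 is the one taken to give the (S)-acetal (the catalyst, not the remote acyl stereocentre, fixes C1).

Step 1
Reactants: 1 furfuryl alcohol
Product: 2 rac-6-hydroxy-2H-pyran-3(6H)-one
Conditions: NBS (1.05 equiv), NaHCO3 (2 equiv), THF/H2O 4:1, 0 °C
Reagents that add atoms: water, O
Why: Achmatowicz rearrangement (oxidation of the furan, ring opening to the ene-dione, re-closure through the primary alcohol) gives the hemiacetal that already holds C1, O2, C3, C4 and the C5=C9 enone; the hemiacetal centre is labile, so no stereocentre is fixed.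

Step 2
Reactants: 3 (S)-3-methylpentanoic acid (2 equiv)
Product: 4 (S,S)-3-methylpentanoic anhydride
Conditions: DCC (0.5 equiv), CH2Cl2, 0 → 23 °C; filter
Reagents that add atoms: none
Why: carbodiimide dehydration of two acid molecules gives the symmetrical anhydride, and the β-stereocentre cannot epimerise.

Step 3
Reactants: 2 rac-6-hydroxy-2H-pyran-3(6H)-one; 4 (S,S)-3-methylpentanoic anhydride
Product: 5 (2S)-5-oxo-5,6-dihydro-2H-pyran-2-yl (3S)-3-methylpentanoate
Conditions: (S)-benzotetramisole (5 mol %), 2,6-lutidine (1.2 equiv), CHCl3, 0 °C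
Reagents that add atoms: none
Why: isothiourea-catalysed dynamic kinetic O-acylation: the lactol enantiomers interconvert through the open ene-dione aldehyde while the chiral N-acyl isothiouronium ion acylates one faster, which sets C1 (S) and installs the ester the target carries at C1.

Step 4
Reactants: 5 enone acyl acetal (the acylated pyranone of the preceding step); 6 ketene diethyl acetal
Product: 8 cis-fused head-to-tail cycloadduct (C7 diethyl ketal), via trans-fused cycloadduct 7 (not isolated)
Conditions: hν (medium-pressure Hg lamp, Pyrex, λ > 300 nm), ketene acetal in about tenfold excess, CH2Cl2, −40 °C; evaporate (the surplus ketene acetal distils off unchanged); DBU (5 mol %), CH2Cl2, 0 °C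
Reagents that add atoms: none
Why: enone–alkene [2+2] photocycloaddition, a one-to-one addition that keeps every atom of both partners, runs in the head-to-tail sense and puts the ketal carbon C7 on the β-carbon C9 and C6 on C5; the alkene should add anti to the C1 acyloxy group (sets C9), and catalytic base equilibration at C5 (α to the ketone) turns the trans-fused isomer into the more stable cis ring fusion (sets C5).

Step 5
Reactants: 8 cis-fused cycloadduct
Product: 9 C3=C4 enol triflate
Conditions: KHMDS (1.05 equiv), THF, −78 °C; PhNTf2 (1.1 equiv), −78 → −30 °C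
Reagents that add atoms: N-phenylbis(trifluoromethanesulfonimide), O=S(=O)(N(c1ccccc1)S(=O)(=O)C(F)(F)F)C(F)(F)F
Why: kinetic deprotonation at the unhindered C3 methylene rather than the cyclobutane ring-fusion C5, then O-sulfonylation, gives the enol triflate that masks the C4 ketone and later accepts C11.

Step 6
Reactants: 9 C3=C4 enol triflate
Product: 10 cyclobutanone (C7=O)
Conditions: TsOH·H2O (10 mol %), acetone/H2O 10:1, 23 °C; neutral work-up
Reagents that add atoms: water, O
Why: acid-catalysed ketal hydrolysis, with the anomeric ester protected from ionisation because O2 is conjugated to the electron-poor enol triflate.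

Step 7
Reactants: 10 cyclobutanone; 11 ethyl diazoacetate
Product: 12 C7 carbinol bearing the exo C(=N2)CO2Et group
Conditions: LDA (1.25 equiv) and ethyl diazoacetate (1.3 equiv), THF, −78 °C; add the cyclobutanone, −78 °C; AcOH quench at −78 °C
Reagents that add atoms: none
Why: aldol-type addition of lithiated ethyl diazoacetate to the strained ketone should occur from the exo (β) face, away from the pyran ring, placing C8 exo and the C7 hydroxyl endo; addition at −78 °C should outrun enolisation.

Step 8
Reactants: 12 β-hydroxy-α-diazo ester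
Product: 13 β-hydroxy-α-keto ester (1-oxalylcyclobutanol)
Conditions: DMDO (1.1 equiv, acetone solution), CH2Cl2, −40 → 0 °C; used crude
Reagents that add atoms: dimethyldioxirane, CC1(C)OO1
Why: oxygen transfer to the diazo carbon with loss of N2 converts the diazo ester into the α-keto ester, and the electron-poor enol triflate alkene should not be epoxidised at this temperature.

Step 9
Reactants: 13 β-hydroxy-α-keto ester
Product: 14 ethyl (1S,4aS,7S,7aS)-7-hydroxy-1-[(3S)-3-methylpentanoyloxy]-6-oxo-4-(triflyloxy)-1,4a,5,6,7,7a-hexahydrocyclopenta[c]pyran-7-carboxylate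
Conditions: Cu(OTf)2 (10 mol %), 4 Å MS, CH2Cl2, 0 → 23 °C
Reagents that add atoms: none
Why: Cu(II) holds the C7 hydroxyl and the C8 ketone carbonyl in a syn chelate, and the C7–C9 σ-bond, aligned with the C8 carbonyl π*, shifts to C8 while C7 becomes the ketone; this is a suprafacial 1,2-shift with retention at C9, driven by release of cyclobutane strain. The closest known reaction type is the α-ketol (acyloin) rearrangement of 1-acylcyclobutanols and of β-hydroxy-α-dicarbonyls to 2-hydroxycyclopentanones under Lewis acid catalysis. The cyclopentane C5–C6–C7–C8–C9 is not closed by a cyclisation: it arises from the cyclobutane C5–C6–C7–C9 by ring enlargement, the exocyclic carbon C8 entering between C7 and C9. The new stereocentre C8 is controlled by the C7 configuration from step 7 (oxalyl exo, hydroxyl endo): in the chelated rotamer C9 attacks the carbonyl face that leaves the C8 hydroxyl α (face of C1) and the ester carbon C10 β (face of H-9). The selectivity needed is regiochemical, migration of the ring-fusion methine C9 rather than the C6 methylene, and it rests on the higher migratory aptitude of the more substituted carbon; the enol triflate and the C1 ester are spectators.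

Step 10
Reactants: 14 ring-expanded α-hydroxy-β-keto ester
Product: 15 ethyl (1S,4aS,6S,7S,7aS)-6,7-dihydroxy-1-[(3S)-3-methylpentanoyloxy]-4-(triflyloxy)-1,4a,5,6,7,7a-hexahydrocyclopenta[c]pyran-7-carboxylate
Conditions: Me4NBH(OAc)3 (5 equiv), MeCN/AcOH 1:1, −30 °C
Reagents that add atoms: none
Why: Saksena–Evans hydroxyl-directed reduction: the 8α-alkoxyborohydride delivers hydride to the α-face of the C7 ketone, giving the trans 7β,8α-diol without touching the esters.

Step 11
Reactants: 15 7β,8α-diol ethyl ester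
Product: 16 (1S,4aS,6S,7R,7aS)-6,7-dihydroxy-7-(hydroxymethyl)-4-(triflyloxy)-1,4a,5,6,7,7a-hexahydrocyclopenta[c]pyran-1-yl (3S)-3-methylpentanoate
Conditions: BH3·SMe2 (3 equiv), NaBH4 (5 mol %), THF, 0 → 23 °C; MeOH quench
Reagents that add atoms: none
Why: borane/catalytic borohydride reduction of an α-hydroxy ester proceeds through a cyclic dialkoxyborane that activates only the C10 ester, so the unactivated C1 ester and the enol triflate should survive.

Step 12
Reactants: 17 (E)-p-coumaric acid
Product: 19 (E)-4-(tert-butyldimethylsilyloxy)cinnamic acid, via bis-silyl derivative 18 (not isolated)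
Conditions: TBSCl (2.3 equiv), imidazole (5 equiv), DMF, 23 °C; then AcOH/THF/H2O 3:1:1, 23 °C
Reagents that add atoms: tert-butyldimethylsilyl chloride, CC(C)(C)[Si](C)(C)Cl
Why: silylation of both acidic OH groups followed by selective hydrolysis of the far more labile silyl ester leaves the aryl silyl ether.

Step 13
Reactants: 16 triol; 19 (E)-4-(tert-butyldimethylsilyloxy)cinnamic acid
Product: 20 10-O-[(E)-4-(TBSO)cinnamoyl] enol triflate
Conditions: silyl-protected acid (1.05 equiv), DIC (1.1 equiv), DMAP (0.1 equiv), CH2Cl2, −20 → 0 °C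
Reagents that add atoms: none
Why: Steglich esterification should take the primary C10 hydroxyl well ahead of the hindered secondary C7 and tertiary C8 hydroxyls.

Step 14
Reactants: 20 coumarate enol triflate; 21 (tributylstannyl)methanol
Product: 22 O-TBS-protected target
Conditions: stannane (1.5 equiv), Pd(PPh3)4 (10 mol %), LiCl (3 equiv), 1,4-dioxane, 90 °C
Reagents that add atoms: none
Why: Stille coupling of the enol triflate with the hydroxymethylstannane installs C11 at the alcohol oxidation level under neutral conditions that tolerate the free diol, both esters and the acyl acetal.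

Step 15
Reactants: 22 O-TBS-protected target
Product: 23 target
Conditions: TBAF (1.2 equiv), AcOH (1.5 equiv), THF, 0 °C
Reagents that add atoms: none
Why: buffered fluoride cleaves the aryl silyl ether, the most fluoride-labile group present, while the acetic acid buffer suppresses acyl migration and loss of the C1 acyl acetal.

**Compound list**
1 | furfuryl alcohol | OCc1ccco1 | starting material
2 | rac-6-hydroxy-2H-pyran-3(6H)-one | OC1OCC(=O)C=C1 | intermediate
3 | (S)-3-methylpentanoic acid | CC[C@H](C)CC(=O)O | starting material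
4 | (S,S)-3-methylpentanoic anhydride | CC[C@H](C)CC(=O)OC(=O)C[C@@H](C)CC | intermediate
5 | (2S)-5-oxo-5,6-dihydro-2H-pyran-2-yl (3S)-3-methylpentanoate (acetal carbon = C1) | CC[C@H](C)CC(=O)O[C@@H]1OCC(=O)C=C1 | intermediate
6 | 1,1-diethoxyethene (ketene diethyl acetal) | C=C(OCC)OCC | starting material
7 | trans-fused head-to-tail cycloadduct (C5 epimer of 8) | CC[C@H](C)CC(=O)O[C@@H]1OCC(=O)[C@@H]2CC(OCC)(OCC)[C@@H]12 | intermediate
8 | cis-fused cycloadduct: 8,8-diethoxy-5-oxo-3-oxabicyclo[4.2.0]oct-2-yl (3S)-3-methylpentanoate; ketal carbon C7 on C9, C6 on C5, H-5/H-9 cis and on the face of the C1 acyloxy group | CC[C@H](C)CC(=O)O[C@@H]1OCC(=O)[C@H]2CC(OCC)(OCC)[C@@H]12 | intermediate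
9 | C3=C4 enol triflate of 8: 8,8-diethoxy-5-(triflyloxy)-3-oxabicyclo[4.2.0]oct-4-en-2-yl ester | CC[C@H](C)CC(=O)O[C@@H]1OC=C(OS(=O)(=O)C(F)(F)F)[C@H]2CC(OCC)(OCC)[C@@H]12 | intermediate
10 | cyclobutanone: 8-oxo-5-(triflyloxy)-3-oxabicyclo[4.2.0]oct-4-en-2-yl ester | CC[C@H](C)CC(=O)O[C@@H]1OC=C(OS(=O)(=O)C(F)(F)F)[C@H]2CC(=O)[C@@H]12 | intermediate
11 | ethyl diazoacetate | CCOC(=O)C=[N+]=[N-] | starting material
12 | β-hydroxy-α-diazo ester: C7 hydroxyl endo (α), C(=N2)CO2Et exo (β) | CC[C@H](C)CC(=O)O[C@@H]1OC=C(OS(=O)(=O)C(F)(F)F)[C@H]2C[C@](O)(C(=[N+]=[N-])C(=O)OCC)[C@@H]12 | intermediate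
13 | β-hydroxy-α-keto ester (1-ethoxyoxalyl cyclobutanol) | CC[C@H](C)CC(=O)O[C@@H]1OC=C(OS(=O)(=O)C(F)(F)F)[C@H]2C[C@](O)(C(=O)C(=O)OCC)[C@@H]12 | intermediate
14 | ethyl (1S,4aS,7S,7aS)-7-hydroxy-1-[(3S)-3-methylpentanoyloxy]-6-oxo-4-(triflyloxy)-1,4a,5,6,7,7a-hexahydrocyclopenta[c]pyran-7-carboxylate (8α-OH, 8β-CO2Et) | CC[C@H](C)CC(=O)O[C@@H]1OC=C(OS(=O)(=O)C(F)(F)F)[C@H]2CC(=O)[C@](O)(C(=O)OCC)[C@@H]12 | intermediate
15 | ethyl (1S,4aS,6S,7S,7aS)-6,7-dihydroxy-1-[(3S)-3-methylpentanoyloxy]-4-(triflyloxy)-1,4a,5,6,7,7a-hexahydrocyclopenta[c]pyran-7-carboxylate (7β-OH, 8α-OH) | CC[C@H](C)CC(=O)O[C@@H]1OC=C(OS(=O)(=O)C(F)(F)F)[C@H]2C[C@H](O)[C@](O)(C(=O)OCC)[C@@H]12 | intermediate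
16 | (1S,4aS,6S,7R,7aS)-6,7-dihydroxy-7-(hydroxymethyl)-4-(triflyloxy)-1,4a,5,6,7,7a-hexahydrocyclopenta[c]pyran-1-yl (3S)-3-methylpentanoate | CC[C@H](C)CC(=O)O[C@@H]1OC=C(OS(=O)(=O)C(F)(F)F)[C@H]2C[C@H](O)[C@](O)(CO)[C@@H]12 | intermediate
17 | (E)-p-coumaric acid | OC(=O)/C=C/c1ccc(O)cc1 | starting material
18 | tert-butyldimethylsilyl (E)-4-(tert-butyldimethylsilyloxy)cinnamate | CC(C)(C)[Si](C)(C)OC(=O)/C=C/c1ccc(O[Si](C)(C)C(C)(C)C)cc1 | intermediate
19 | (E)-4-(tert-butyldimethylsilyloxy)cinnamic acid | OC(=O)/C=C/c1ccc(O[Si](C)(C)C(C)(C)C)cc1 | intermediate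
20 | 10-O-[(E)-4-(TBSO)cinnamoyl] derivative of 16 | CC[C@H](C)CC(=O)O[C@@H]1OC=C(OS(=O)(=O)C(F)(F)F)[C@H]2C[C@H](O)[C@](O)(COC(=O)/C=C/c3ccc(O[Si](C)(C)C(C)(C)C)cc3)[C@@H]12 | intermediate
21 | (tributylstannyl)methanol | OC[Sn](CCCC)(CCCC)CCCC | starting material
22 | phenol-O-TBS ether of the target | CC[C@H](C)CC(=O)O[C@@H]1OC=C(CO)[C@H]2C[C@H](O)[C@](O)(COC(=O)/C=C/c3ccc(O[Si](C)(C)C(C)(C)C)cc3)[C@@H]12 | intermediate
23 | [(1S,4aS,6S,7R,7aS)-6,7-dihydroxy-4-(hydroxymethyl)-7-{[(E)-3-(4-hydroxyphenyl)prop-2-enoyl]oxymethyl}-1,4a,5,6,7,7a-hexahydrocyclopenta[c]pyran-1-yl] (3S)-3-methylpentanoate | CC[C@H](C)CC(=O)O[C@@H]1OC=C(CO)[C@H]2C[C@H](O)[C@](O)(COC(=O)/C=C/c3ccc(O)cc3)[C@@H]12 | target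

**Count and risks**
Total steps: 15. Longest linear sequence: 13 (steps 1, 3–11, 13–15).

Risk 1, step 9. The shift could go through migration of the C6 methylene instead of the ring-fusion carbon C9, giving the wrong ring-expanded constitution; C9 carries the electron-poor acetal carbon, which may lower its migratory aptitude. Fallback (from 10, returning at 14): block C6. Two rounds of kinetic silyl enol ether formation toward C6 (LiHMDS/TMSCl, −78 °C) and chlorination with NCS should give the 6,6-dichlorocyclobutanone F1. DBU-catalysed aldol addition of ethyl diazoacetate should give the diazo alcohol F2, and DMDO the keto ester F3. The Cu(II)-mediated shift, in which the CCl2 carbon cannot migrate, should then give the 6,6-dichlorocyclopentanone F4. Bu3SnH/AIBN (benzene, 80 °C) removes both chlorines and returns 14.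

Risk 2, step 7. The basic diazo-enolate could deprotonate the cyclobutanone at C9, followed by β-elimination of the C1 carboxylate, or the adduct could undergo retro-aldol on warming. Fallback (from 10, returning at 13): a non-basic Mukaiyama aldol. Cyclobutanone 10 with 1-ethoxy-1,2-bis(trimethylsilyloxy)ethene and BF3·OEt2 (CH2Cl2, −78 °C), followed by a desilylating work-up, should give the α,β-dihydroxy ester F5 by exo attack (C8 epimers, both usable). Dess–Martin oxidation of its secondary alcohol gives 13.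

Risk 3, step 11. The borane reduction could lose chemoselectivity, through hydride attack on the anomeric ester or hydroboration of the enol triflate. Fallback (from 10, returning at 16): make C10 a carboxylic acid, which borane reduces much faster than any ester. Steps 7–10 are run with 2,2,2-trichloroethyl diazoacetate in place of 11, giving in turn the diazo alcohol F6, the keto ester F7, the ring-expanded cyclopentanone F8 and the 7β,8α-diol ester F9. Zn in AcOH/THF removes the trichloroethyl group to give the acid F10, and BH3·THF at 0 °C reduces the acid to 16.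

Further compounds
F1 | step 9 | 6,6-dichloro derivative of cyclobutanone 10 | CC[C@H](C)CC(=O)O[C@@H]1OC=C(OS(=O)(=O)C(F)(F)F)[C@H]2C(Cl)(Cl)C(=O)[C@@H]12
F2 | step 9 | 6,6-dichloro β-hydroxy-α-diazo ester | CC[C@H](C)CC(=O)O[C@@H]1OC=C(OS(=O)(=O)C(F)(F)F)[C@H]2C(Cl)(Cl)[C@](O)(C(=[N+]=[N-])C(=O)OCC)[C@@H]12
F3 | step 9 | 6,6-dichloro β-hydroxy-α-keto ester | CC[C@H](C)CC(=O)O[C@@H]1OC=C(OS(=O)(=O)C(F)(F)F)[C@H]2C(Cl)(Cl)[C@](O)(C(=O)C(=O)OCC)[C@@H]12
F4 | step 9 | 6,6-dichloro derivative of cyclopentanone 14 | CC[C@H](C)CC(=O)O[C@@H]1OC=C(OS(=O)(=O)C(F)(F)F)[C@H]2C(Cl)(Cl)C(=O)[C@](O)(C(=O)OCC)[C@@H]12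
F5 | step 7 | α,β-dihydroxy ester (C7 carbinol, C8 secondary alcohol, C8 epimers) | CC[C@H](C)CC(=O)O[C@@H]1OC=C(OS(=O)(=O)C(F)(F)F)[C@H]2C[C@](O)(C(O)C(=O)OCC)[C@@H]12
F6 | step 11 | 2,2,2-trichloroethyl analogue of diazo alcohol 12 | CC[C@H](C)CC(=O)O[C@@H]1OC=C(OS(=O)(=O)C(F)(F)F)[C@H]2C[C@](O)(C(=[N+]=[N-])C(=O)OCC(Cl)(Cl)Cl)[C@@H]12
F7 | step 11 | 2,2,2-trichloroethyl analogue of keto ester 13 | CC[C@H](C)CC(=O)O[C@@H]1OC=C(OS(=O)(=O)C(F)(F)F)[C@H]2C[C@](O)(C(=O)C(=O)OCC(Cl)(Cl)Cl)[C@@H]12
F8 | step 11 | 2,2,2-trichloroethyl analogue of cyclopentanone 14 | CC[C@H](C)CC(=O)O[C@@H]1OC=C(OS(=O)(=O)C(F)(F)F)[C@H]2CC(=O)[C@](O)(C(=O)OCC(Cl)(Cl)Cl)[C@@H]12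
F9 | step 11 | 2,2,2-trichloroethyl analogue of diol ester 15 | CC[C@H](C)CC(=O)O[C@@H]1OC=C(OS(=O)(=O)C(F)(F)F)[C@H]2C[C@H](O)[C@](O)(C(=O)OCC(Cl)(Cl)Cl)[C@@H]12
F10 | step 11 | 7β,8α-dihydroxy C10 carboxylic acid | CC[C@H](C)CC(=O)O[C@@H]1OC=C(OS(=O)(=O)C(F)(F)F)[C@H]2C[C@H](O)[C@](O)(C(=O)O)[C@@H]12
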